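common to all: J 200 mM (held)
- green: L 1.5 M; the very flask that is asked about, followed so far
- ochre: L 2.2 M; run made earlier
- flask: L 1.5 M; time 12 h

- green (time / min: Z / %, L / %): 10.0: 0.1, 99.2; 25.0: 1.6, 99.4; 60.0: 3.1, 97.3; 120: 8.3, 92.0
- ochre (time / h: Z / %, L / %): 0.417: 1.1, 98.9; 0.833: 1.9, 98.0; 2.00: 6.0, 93.1; 5.00: 17.5, 81.7

(each reading ± 0.5 percentage points)

1. how much Z there is at 12 h, in percent of the L charged
2. concentration of X in solution at 3.0 h, in percent of saturation
3. the change that raises the amount of Z at 12 h, in percent of the L charged most ("none" if none brings more than 2 percentage points) (theta / alpha / none)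
4. amount of Z at 12 h, in percent of the L charged, after theta

- at the start none of J is in solution
- X is what J becomes in solution

- theta: doubling the saturation concentration of J, all else as stated
- alpha: doubling the transfer coefficient of J, all else as stated

**Two charges.** The ochre charge of L stood to the green one at 1.47, so I asked what fraction of its L each run lost per hour. The last ochre reading gave 0.0404 h⁻¹ for the pace k, the natural logarithm of L charged over L left, divided by the time; this is an apparent first-order constant. The last green reading gave 0.0417 h⁻¹, so green stood to ochre at 1.03, a smaller ratio than that of the charges.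

**Carrying forward.** I kept the ochre k, since its loss of 18.3% was larger than the green loss of 8.00% and so stood further clear of the scatter. Run to 12 h, with all L lost read as Z, that k gave Z 38.4% in the green flask, and I committed to that.

**Weak link.** The ochre k was an average from the start of that run. Between 2.00 h and 5.00 h the ochre pace read 0.0435 h⁻¹, faster than k. Running that later pace on from the last ochre reading gave 39.8% for the green flask, so I held Z between these two figures.

**The forecast.** It said 64% for Z at 12 h, 96% of saturation for X at 3.0 h, theta as the better change, and 97% for Z after it, reading that “the rate is nearly zero order in L”. Its Z stood higher than my reckoning, which took a fixed fraction of L per hour instead of a fixed amount.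

**The flask.** The green flask gave Z 36.9% at 12 h and X 75.9% of saturation at 3.0 h. The better change was theta: theta added 15 percentage points and alpha 1.9 points, and theta brought Z to 52.4%.

    L + X ⇌ Z + Q (K = 2.50, k = 1.00 × 10⁻⁴ M⁻¹ s⁻¹)
    J ⇌ X, rate k2*(csat - [X]) (kL = 4.10 × 10⁻⁴ s⁻¹)

**Way back.** The green flask's own pace up to 12 h, from the L left, was 0.0384 h⁻¹, against 0.0404 h⁻¹ for k. Up to then the backward turnover of L + X to Z + Q in the green flask came to 30% of the forward one, and at 120 h Z in that flask stood at 43.4%. For the green flask read at 3.0 h, k gave Z 11.4%; the computed result was 12.3%.

All runs were computed with made-up constants.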